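## Structural features

The target is a 2,3,4-trisubstituted oxolane (O1, C2, C3, C4, C5). C2 bears a 4-hydroxy-3-methoxyphenyl group, C3 a CH2O arm (C9) esterified with (E)-p-coumaric acid, C4 a 4-hydroxy-3-methoxybenzyl group (benzylic carbon C7'), and C5 is a methylene. The three stereocentres are contiguous, (2S,3S,4R): aryl and C9 arm are cis (2,3-cis), C9 arm and benzyl are trans (3,4-trans). This is the less stable arrangement at C2/C3, the one that equilibrating acid-mediated ring closures do not deliver. The C2–O1 bond is a p-hydroxybenzylic ether: acid can ionise it towards a quinone-methide-like cation and phenoxide can open it, and either event epimerises C2 or opens the ring. The coumarate is a conjugated enoate ester that does not tolerate hydride, dissolving metal, hydroxide or hydrogenation, and the three phenols are nucleophilic and oxidation-prone. The real difficulty is to create the 2,3-cis pair with absolute control and then to carry C2 through ring reduction and deprotection without letting it ionise; a donor-substituted aryl group makes both harder, so the phenols travel as arenesulfonates (Ts = 4-methylbenzenesulfonyl) in this plan. The key step uses the fact that C2 is a carbinol carbon bonded to C3, and that C3 stands β to C5. With C5 at the carboxyl level the ring is a γ-butyrolactone whose C2–C3 and O1–C5 bonds come from an aryl aldehyde and an enal homoenolate, C4 then being the lactone α-carbon. Lactone locants (4S,5S) correspond to oxolane C3 and C2; this mapping was re-derived from the target SMILES and is consistent.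

## Logic of the disconnections

17 ⇒ 15 + 16. The ester bond at C9–O is cut first, because the enoate is the group least tolerant of hydrides, dissolving metals and hydroxide and should enter after all such steps. The core is separated from a commercial acid. The forward esterification must activate the single aliphatic hydroxyl and leave three phenols alone, without base.

15 ⇒ 14 ⇒ 13. The O–Si bond at C9 and the two aryl O–S bonds are cut. Sulfonates on the phenols and a bulky silyl ether on C9–O keep C2 from ionising and keep the primary oxygen inert during the lactone chemistry. Every earlier intermediate is then free of acidic OH groups and of donor-activated benzylic C–O bonds. The two deprotections must touch neither C2–O1 nor a stereocentre, and must precede the attachment of 16.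

13 ⇒ 12 ⇒ 11. The two C5–H bonds are exchanged for C5=O. Raising C5 to the carboxyl level makes C4 enolisable and makes O1–C5 an acyl bond, which the next two cuts need; no stereocentre is involved. The forward reduction must pass through an oxocarbenium ion at C5 while the benzylic C2–O1 bond stays intact.

11 ⇒ 9 + 4 (through 10). The C4–C7' bond is cut. C4 is the lactone α-carbon and both neighbouring substituents lie on one face, so an enolate alkylation should place the benzyl group trans. One stereocentre and one arene are removed. The base must spare the sulfonates and the electrophile must react at low temperature.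

9 ⇒ 8 + 2. C2–C3 and O1–C5 are cut together. This is the strategic cut: the ring, two adjacent stereocentres and two bonds dissolve into two achiral aldehydes. The forward step needs polarity reversal at the β-carbon of 8, cis selectivity, absolute control by the catalyst, and preference for 2 over a second molecule of 8 as acceptor. The last demand is why 2 carries a sulfonate and not a donor silyl ether, and why the oxygen at C9 bears a poor leaving group.

8 ⇒ 6 ⇒ 5 (through 7). The aldehyde oxidation level and the O–Si bond are removed. This leads to a symmetrical commercial diol. The forward steps need monoprotection and an (E) double bond.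

4 ⇒ 3 ⇒ 2 ⇒ 1. C–Br, then the carbonyl reduction, then O–S are retraced. Both aryl units come from 1 through the same intermediate 2, so one protection serves both branches.

## Other disconnections considered

Alternative 1: The cut removes the two exocyclic bonds C4–C7' and C3–C9 and keeps O1 and C2–C5 as the butenolide A2, in which the lactone carbonyl is the future C2 and the acetal carbon the future C5.
- Forward step: the 2-lithio derivative of dithiane A3 would add to C4 of A2 on the face away from the menthyloxy group. The lactone enolate would then be trapped at C3 by monomeric CH2O on the face away from the new C4 substituent, giving A1 with 3,4-trans and no new ring.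
- In favour: the absolute configuration comes from a cheap, recrystallisable auxiliary acetal and not from a catalyst. Two stereocentres and two skeletal bonds arise in one flask by a well-established conjugate addition–enolate trapping. The step does not depend on the electronic character of an aryl aldehyde.
- Against here: the step says nothing about C2. The lactone carbonyl of A1 must still become an aryl-bearing carbinol carbon cis to the C3 arm, the acetal carbon must be reduced to CH2, the dithiane must be desulfurised, and the β-hydroxy lactone (prone to retro-aldol cleavage and dehydration) must be protected. The 2,3-cis problem is only postponed.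
- Comparison: structurally it decorates a preformed ring, whereas the chosen plan builds ring and C2/C3 first and adds C7' afterwards. Mechanistically both set 3,4-trans by attack anti to an existing substituent, and on that relation Alternative 1 is the equal of the chosen alkylation. In security of absolute configuration it is the better plan, since auxiliary control is more predictable than the enantioselectivity of the carbene step. In step economy it is clearly worse, because many redox and protecting-group operations separate A1 from an intermediate of the level of 13.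

Alternative 2: The cut is again C2–C3, but made within one molecule. The oxolane is traced back to the seven-membered enol acetal A5, whose acetal carbon is C2, whose O3–C4 unit is O1–C5 and whose enol ether carbons become C3 and C9.
- Forward step: Me3SiOTf at −78 °C would ionise the acetal on the enol-ether side to an aryl-stabilised oxocarbenium ion tethered to an enol carbon. C–C recombination (an intramolecular aldol-type, Prins-like capture) would contract the ring to aldehyde A4, 2,3-cis under kinetic control and 3,4-trans by the bias of the benzyl-bearing centre.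
- In favour: one stereocentre controls the other two in a single step. The oxolane arrives at its final oxidation level, so no lactone has to be reduced. C9 arrives as an aldehyde, one reduction away from an alcohol of the type of 15. The benzyl arm is in place before the key step, so no enolate alkylation is needed.
- Against here: A5 must itself be a single enantiomer with a regiodefined enol ether, which calls for an asymmetric alkene isomerisation or a chiral-pool diol. That step is no better secured than the carbene annulation. The 4-silyloxy-3-methoxyphenyl group makes the oxocarbenium ion long-lived, so reopening of A4 (a β-alkoxy aldehyde) and reclosure to the 2,3-trans isomer, and enolisation at C3, threaten the kinetic product. The electron-withdrawing phenol protection that tames C2 in the chosen plan cannot be used, because the ionisation needs a donor aryl group.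
- Comparison: structurally it is the same strategic bond, with O1/C5 carried as an ether and not as a lactone. Mechanistically it is cation–enol recombination against homoenolate addition, and the kinetic cis selectivity is arguably at least equal in Alternative 2. After the key step Alternative 2 is the better plan (reduction, esterification, deprotection against six operations); before it, it is longer, so similar totals are expected.

Key step: step 6

Remark: the sense of asymmetric induction of the aminoindanol-derived triazolium catalyst on this enal/aldehyde pair cannot be assigned beforehand; the catalyst enantiomer that delivers (4S,5S)-9 is meant, both enantiomers being available from the two cis-1-amino-2-indanols.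
Remark: catalyst-bound and ion-pair species are treated in the Why lines; numbers are given to species that persist as a separate stage of a step (7 and 10).

Step 1
Reactants: 1 vanillin
Product: 2 4-formyl-2-methoxyphenyl 4-methylbenzenesulfonate
Conditions: TsCl, Et3N, DMAP (cat.), CH2Cl2, 0 °C → rt
Reagents that add atoms: 4-methylbenzenesulfonyl chloride, Cc1ccc(S(=O)(=O)Cl)cc1
Why: O-Sulfonylation of a phenol under amine base. The sulfonate replaces a donor silyl ether so that the aldehyde is a better acceptor in step 6, later benzylic C–O bonds resist Lewis acid, and the group survives amide base, hydride and BF3.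

Step 2
Reactants: 2 4-formyl-2-methoxyphenyl 4-methylbenzenesulfonate
Product: 3 4-(hydroxymethyl)-2-methoxyphenyl 4-methylbenzenesulfonate
Conditions: NaBH4, MeOH/THF, 0 °C
Reagents that add atoms: none
Why: Borohydride reduction of an aryl aldehyde; aryl sulfonates are inert to NaBH4.

Step 3
Reactants: 3 4-(hydroxymethyl)-2-methoxyphenyl 4-methylbenzenesulfonate
Product: 4 4-(bromomethyl)-2-methoxyphenyl 4-methylbenzenesulfonate
Conditions: PBr3 (0.4 equiv), CH2Cl2, 0 °C
Reagents that add atoms: phosphorus tribromide, BrP(Br)Br
Why: Conversion of a benzylic alcohol into the bromide by SN2 displacement of its phosphite ester. The sulfonyloxy group makes this bromide much less prone to ionisation and self-condensation than a 4-silyloxy analogue.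

Step 4
Reactants: 5 (Z)-but-2-ene-1,4-diol
Product: 6 (Z)-4-(tert-butyldiphenylsilyloxy)but-2-en-1-ol
Conditions: 5 (4 equiv), tBuPh2SiCl (1 equiv), imidazole, THF, 0 °C → rt
Reagents that add atoms: tert-butyl(chloro)diphenylsilane, CC(C)(C)[Si](Cl)(c1ccccc1)c1ccccc1
Why: Statistical monosilylation of a symmetrical diol used in excess; the excess diol is removed by aqueous washing. The diphenyl-tert-butylsilyl ether is chosen over a dimethyl-tert-butylsilyl ether because it withstands BF3·OEt2 in step 9 and is a poor leaving group and slow to migrate.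

Step 5
Reactants: 6 (Z)-4-(tert-butyldiphenylsilyloxy)but-2-en-1-ol
Product: 8 (E)-4-(tert-butyldiphenylsilyloxy)but-2-enal, via (Z)-enal 7 (not isolated)
Conditions: [C5H5NH][CrO3Cl] (pyridinium chlorochromate, 1.5 equiv), Celite, CH2Cl2, rt
Reagents that add atoms: none
Why: Chlorochromate oxidation of a primary allylic alcohol. Under the mildly acidic, unbuffered conditions the first-formed (Z)-enal 7 should equilibrate to the more stable conjugated (E)-enal 8, so oxidation and isomerisation occur in one flask.

Step 6
Reactants: 8 (E)-4-(tert-butyldiphenylsilyloxy)but-2-enal; 2 4-formyl-2-methoxyphenyl 4-methylbenzenesulfonate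
Product: 9 (4S,5S)-4-[(tert-butyldiphenylsilyloxy)methyl]-5-[3-methoxy-4-(tosyloxy)phenyl]dihydrofuran-2(3H)-one (4,5-cis)
Conditions: chiral N-mesityl aminoindanol-derived triazolium BF4 salt (10 mol%), DBU (10 mol%), THF/tBuOH 10:1, rt; 2 (2 equiv), 8 added over 8 h
Reagents that add atoms: none
Why: The free carbene adds to the aldehyde of 8 and proton transfer gives the conjugated enaminol, whose β-carbon (lactone C4, oxolane C3) is nucleophilic. This carbon attacks the carbonyl carbon of 2 (lactone C5, oxolane C2); the enol azolium tautomerises to the acyl azolium, and the alkoxide acylates, which releases the carbene. The closest known reaction type is the carbene-catalysed homoenolate annulation of enals with aromatic aldehydes to cis-γ-butyrolactones. The single ring closes by 5-exo-trig O-acylation of the alkoxide on the acyl azolium carbonyl, forming the lactone O1–C2 bond (oxolane O1–C5). The configuration at lactone C4 is set by the open face of the planar enaminol, the indane wall of the catalyst shielding the other. The configuration at C5 follows from the aldehyde face, held relative to C4 in a compact transition state with a hydrogen bond from the enaminol OH to the aldehyde oxygen, which places aryl and CH2OSi cis. The step needs cross-annulation to win over self-annulation of 8 and over benzoin-type pathways; the sulfonate makes 2 an electron-poor acceptor, 2 is used in excess with slow addition of 8, and the N-mesityl group favours homoenolate formation. Loss of the oxygen substituent from C9 of the enaminol should be slow because a silanolate is a poor leaving group.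

Step 7
Reactants: 9 (4S,5S)-4-[(tert-butyldiphenylsilyloxy)methyl]-5-[3-methoxy-4-(tosyloxy)phenyl]dihydrofuran-2(3H)-one; 4 4-(bromomethyl)-2-methoxyphenyl 4-methylbenzenesulfonate
Product: 11 (3R,4S,5S)-3-[3-methoxy-4-(tosyloxy)benzyl]-4-[(tert-butyldiphenylsilyloxy)methyl]-5-[3-methoxy-4-(tosyloxy)phenyl]dihydrofuran-2(3H)-one, via lithium enolate 10 (not isolated)
Conditions: LiN(SiMe3)2 (1.1 equiv), THF, −78 °C; then 4 (1.2 equiv), DMPU, −78 → −40 °C
Reagents that add atoms: none
Why: Alkylation of a γ-butyrolactone enolate. In enolate 10 the C4 arm and the C5 aryl group shield the same face, so the benzyl bromide should enter from the opposite face and set C3 as R, trans to the C4 arm. The silylamide is used in place of a dialkylamide to spare the aryl sulfonates.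

Step 8
Reactants: 11 (3R,4S,5S)-3-[3-methoxy-4-(tosyloxy)benzyl]-4-[(tert-butyldiphenylsilyloxy)methyl]-5-[3-methoxy-4-(tosyloxy)phenyl]dihydrofuran-2(3H)-one
Product: 12 (3R,4S,5S)-3-[3-methoxy-4-(tosyloxy)benzyl]-4-[(tert-butyldiphenylsilyloxy)methyl]-5-[3-methoxy-4-(tosyloxy)phenyl]tetrahydrofuran-2-ol (both anomers)
Conditions: iBu2AlH (1.2 equiv), CH2Cl2, −78 °C; aq. KNaC4H4O6 (tartrate)
Reagents that add atoms: none
Why: Partial reduction of a lactone to the lactol; the tetrahedral aluminium hemiacetal is stable at −78 °C. Aryl sulfonates and the silyl ether are inert to the hydride at this temperature.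

Step 9
Reactants: 12 (3R,4S,5S)-3-[3-methoxy-4-(tosyloxy)benzyl]-4-[(tert-butyldiphenylsilyloxy)methyl]-5-[3-methoxy-4-(tosyloxy)phenyl]tetrahydrofuran-2-ol
Product: 13 (2S,3S,4R)-2-[3-methoxy-4-(tosyloxy)phenyl]-4-[3-methoxy-4-(tosyloxy)benzyl]-3-[(tert-butyldiphenylsilyloxy)methyl]oxolane
Conditions: Et3SiH (3 equiv), BF3·OEt2 (1.5 equiv), CH2Cl2, −78 → −40 °C; aq. NaHCO3
Reagents that add atoms: none
Why: Ionic hydrogenation of a lactol: BF3 ionises the anomeric hydroxyl to the C5 oxocarbenium ion and the silane traps it, creating no stereocentre. The sulfonyloxy groups make both arenes poor donors, so the C2–O1 bond should not ionise and the benzyl ring should not attack the cation.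

Step 10
Reactants: 13 (2S,3S,4R)-2-[3-methoxy-4-(tosyloxy)phenyl]-4-[3-methoxy-4-(tosyloxy)benzyl]-3-[(tert-butyldiphenylsilyloxy)methyl]oxolane
Product: 14 (2S,3S,4R)-2-(4-hydroxy-3-methoxyphenyl)-4-(4-hydroxy-3-methoxybenzyl)-3-[(tert-butyldiphenylsilyloxy)methyl]oxolane
Conditions: Mg turnings (10 equiv), MeOH/THF 4:1, rt; aq. NH4Cl
Reagents that add atoms: none
Why: Reductive S–O cleavage of aryl sulfonates by Mg in MeOH (electron transfer to the arenesulfonyl group, releasing sulfinate and phenoxide), at room temperature and without strong base. It is placed before the coumarate is attached, because this reagent would reduce a conjugated ester; at this stage the molecule has no reducible group.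

Step 11
Reactants: 14 (2S,3S,4R)-2-(4-hydroxy-3-methoxyphenyl)-4-(4-hydroxy-3-methoxybenzyl)-3-[(tert-butyldiphenylsilyloxy)methyl]oxolane
Product: 15 [(2S,3S,4R)-2-(4-hydroxy-3-methoxyphenyl)-4-(4-hydroxy-3-methoxybenzyl)oxolan-3-yl]methanol
Conditions: Bu4NF (1.5 equiv), AcOH (1.5 equiv), THF, 0 °C → rt
Reagents that add atoms: none
Why: Fluoride-induced cleavage of a primary silyl ether. Acetic acid buffers the fluoride so that phenoxide is not built up and opening at C2 through a quinone methide is avoided.

Step 12
Reactants: 15 [(2S,3S,4R)-2-(4-hydroxy-3-methoxyphenyl)-4-(4-hydroxy-3-methoxybenzyl)oxolan-3-yl]methanol; 16 (E)-p-coumaric acid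
Product: 17 [(2S,3S,4R)-2-(4-hydroxy-3-methoxyphenyl)-4-(4-hydroxy-3-methoxybenzyl)oxolan-3-yl]methyl (E)-3-(4-hydroxyphenyl)prop-2-enoate
Conditions: 16 (1.3 equiv), PPh3, iPrO2CN=NCO2iPr, THF, 0 °C → rt, dark
Reagents that add atoms: none
Why: Mitsunobu esterification, a known chemoselective way to esterify phenolic acids with alcohols. Only the aliphatic C9 hydroxyl is turned into an alkoxyphosphonium ion and only the carboxylic acid is acidic enough to act as the pronucleophile, so the three phenols should stay free. C9 is not stereogenic and the (E) double bond is not touched.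

Compound list

1 | vanillin (4-hydroxy-3-methoxybenzaldehyde) | COc1cc(C=O)ccc1O | starting material
2 | 4-formyl-2-methoxyphenyl 4-methylbenzenesulfonate | COc1cc(C=O)ccc1OS(=O)(=O)c1ccc(C)cc1 | intermediate
3 | 4-(hydroxymethyl)-2-methoxyphenyl 4-methylbenzenesulfonate | COc1cc(CO)ccc1OS(=O)(=O)c1ccc(C)cc1 | intermediate
4 | 4-(bromomethyl)-2-methoxyphenyl 4-methylbenzenesulfonate | COc1cc(CBr)ccc1OS(=O)(=O)c1ccc(C)cc1 | intermediate
5 | (Z)-but-2-ene-1,4-diol | OC/C=C\CO | starting material
6 | (Z)-4-(tert-butyldiphenylsilyloxy)but-2-en-1-ol | OC/C=C\CO[Si](c1ccccc1)(c1ccccc1)C(C)(C)C | intermediate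
7 | (Z)-4-(tert-butyldiphenylsilyloxy)but-2-enal (not isolated) | O=C/C=C\CO[Si](c1ccccc1)(c1ccccc1)C(C)(C)C | intermediate
8 | (E)-4-(tert-butyldiphenylsilyloxy)but-2-enal | O=C/C=C/CO[Si](c1ccccc1)(c1ccccc1)C(C)(C)C | intermediate
9 | (4S,5S)-4-[(tert-butyldiphenylsilyloxy)methyl]-5-[3-methoxy-4-(tosyloxy)phenyl]dihydrofuran-2(3H)-one | O=C1C[C@@H](CO[Si](c2ccccc2)(c2ccccc2)C(C)(C)C)[C@@H](c2ccc(OS(=O)(=O)c3ccc(C)cc3)c(OC)c2)O1 | intermediate
10 | lithium enolate of 9 (not isolated) | [Li]OC1=C[C@@H](CO[Si](c2ccccc2)(c2ccccc2)C(C)(C)C)[C@@H](c2ccc(OS(=O)(=O)c3ccc(C)cc3)c(OC)c2)O1 | intermediate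
11 | (3R,4S,5S)-3-[3-methoxy-4-(tosyloxy)benzyl]-4-[(tert-butyldiphenylsilyloxy)methyl]-5-[3-methoxy-4-(tosyloxy)phenyl]dihydrofuran-2(3H)-one | O=C1[C@H](Cc2ccc(OS(=O)(=O)c3ccc(C)cc3)c(OC)c2)[C@@H](CO[Si](c2ccccc2)(c2ccccc2)C(C)(C)C)[C@@H](c2ccc(OS(=O)(=O)c3ccc(C)cc3)c(OC)c2)O1 | intermediate
12 | (3R,4S,5S)-3-[3-methoxy-4-(tosyloxy)benzyl]-4-[(tert-butyldiphenylsilyloxy)methyl]-5-[3-methoxy-4-(tosyloxy)phenyl]tetrahydrofuran-2-ol (both anomers) | COc1cc(C[C@H]2C(O)O[C@H](c3ccc(OS(=O)(=O)c4ccc(C)cc4)c(OC)c3)[C@@H]2CO[Si](c5ccccc5)(c6ccccc6)C(C)(C)C)ccc1OS(=O)(=O)c1ccc(C)cc1 | intermediate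
13 | (2S,3S,4R)-2-[3-methoxy-4-(tosyloxy)phenyl]-4-[3-methoxy-4-(tosyloxy)benzyl]-3-[(tert-butyldiphenylsilyloxy)methyl]oxolane | COc1cc(C[C@H]2CO[C@H](c3ccc(OS(=O)(=O)c4ccc(C)cc4)c(OC)c3)[C@@H]2CO[Si](c5ccccc5)(c6ccccc6)C(C)(C)C)ccc1OS(=O)(=O)c1ccc(C)cc1 | intermediate
14 | (2S,3S,4R)-2-(4-hydroxy-3-methoxyphenyl)-4-(4-hydroxy-3-methoxybenzyl)-3-[(tert-butyldiphenylsilyloxy)methyl]oxolane | COc1cc(C[C@H]2CO[C@H](c3ccc(O)c(OC)c3)[C@@H]2CO[Si](c5ccccc5)(c6ccccc6)C(C)(C)C)ccc1O | intermediate
15 | [(2S,3S,4R)-2-(4-hydroxy-3-methoxyphenyl)-4-(4-hydroxy-3-methoxybenzyl)oxolan-3-yl]methanol | COc1cc(C[C@H]2CO[C@H](c3ccc(O)c(OC)c3)[C@@H]2CO)ccc1O | intermediate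
16 | (E)-p-coumaric acid | OC(=O)/C=C/c1ccc(O)cc1 | starting material
17 | [(2S,3S,4R)-2-(4-hydroxy-3-methoxyphenyl)-4-(4-hydroxy-3-methoxybenzyl)oxolan-3-yl]methyl (E)-3-(4-hydroxyphenyl)prop-2-enoate | COc1cc(C[C@H]2CO[C@H](c3ccc(O)c(OC)c3)[C@@H]2COC(=O)/C=C/c2ccc(O)cc2)ccc1O | target

Total step count: 12. Longest linear sequence: 9 steps (1 → 2 → 3 → 4 → 11 → 12 → 13 → 14 → 15 → 17, or equally 5 → 6 → 8 → 9 → 11 → … → 17).

Least certain steps

Step 6 (key step). The most likely failure is unselective C–C bond formation: the homoenolate may add to a second molecule of 8 or the aldehydes may enter benzoin-type pathways. Facial discrimination at the β-carbon may also be too weak to give high enantiomeric purity, since strong asymmetric induction with simple aryl aldehydes and a γ-oxygenated aliphatic enal is not secured. Erosion of the cis preference and loss of silanolate from C9 of the enaminol are further risks. The fallback replaces carbene umpolung by an enamine anti-aldol; it sets out from 2 and comes back at 9. An anti-aldol is required because an anti relation between the hydroxyl and the α-allyl group maps onto the cis lactone once the ring is closed through the allyl carbons.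
- (R)-Proline-catalysed cross-aldol of pent-4-enal (slow addition, DMF, 4 °C) with 2 should give the anti aldol (2R,3S)-3-hydroxy-3-[3-methoxy-4-(tosyloxy)phenyl]-2-(prop-2-enyl)propanal F1. (R)-Proline is the mirror image of the catalyst whose enamine attacks the Re face of acceptor aldehydes.
- F1 is reduced in the same flask with NaBH4 to (1S,2S)-1-[3-methoxy-4-(tosyloxy)phenyl]-2-(prop-2-enyl)propane-1,3-diol F2.
- tBuPh2SiCl/imidazole silylates the primary hydroxyl to give (1S,2S)-2-[(tert-butyldiphenylsilyloxy)methyl]-1-[3-methoxy-4-(tosyloxy)phenyl]pent-4-en-1-ol F3.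
- Lemieux–Johnson cleavage (OsO4 cat., NaIO4, 2,6-lutidine, dioxane/H2O) gives (4S,5S)-4-[(tert-butyldiphenylsilyloxy)methyl]-5-[3-methoxy-4-(tosyloxy)phenyl]tetrahydrofuran-2-ol F4.
- PhI(OAc)2/TEMPO oxidises F4 to 9.

Step 7. Proton transfer between product and enolate may cause double alkylation and return of 9, and the enolate or the amide may attack a sulfonyl sulfur. The fallback replaces SN2 alkylation by aldol addition and radical deoxygenation; it sets out from 9 (through 10) and 2 and comes back at 11.
- Enolate 10 is added to 2 at −78 °C, again anti to the ring substituents, to give (3S,4S,5S)-3-{hydroxy[3-methoxy-4-(tosyloxy)phenyl]methyl}-4-[(tert-butyldiphenylsilyloxy)methyl]-5-[3-methoxy-4-(tosyloxy)phenyl]dihydrofuran-2(3H)-one F5 (carbinol epimers).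
- PhOC(S)Cl, pyridine and DMAP convert it into the O-phenyl thionocarbonate of F5, F6.
- Barton–McCombie reduction (Bu3SnH, AIBN, toluene, 80 °C) removes the benzylic oxygen and gives 11.

Step 9. Ionisation may occur at the wrong carbon (C2 and not C5), with epimerisation to 2,3-trans or reductive ring opening. The C5 cation may also be captured by the benzyl arene, or the silyl ether may be lost under BF3. The fallback never makes a cation and never breaks the C2–O bond; it sets out from 11 and comes back at 13.
- LiBH4 (THF, 0 °C → rt) reduces the lactone to (1S,2S,3R)-3-[3-methoxy-4-(tosyloxy)benzyl]-2-[(tert-butyldiphenylsilyloxy)methyl]-1-[3-methoxy-4-(tosyloxy)phenyl]butane-1,4-diol F7.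
- MsCl/2,4,6-collidine (CH2Cl2, −20 °C) sulfonylates the primary hydroxyl selectively to give (2R,3S,4S)-4-hydroxy-2-[3-methoxy-4-(tosyloxy)benzyl]-3-[(tert-butyldiphenylsilyloxy)methyl]-4-[3-methoxy-4-(tosyloxy)phenyl]butyl methanesulfonate F8.
- KOtBu (THF, 0 °C) closes the oxolane by 5-exo-tet Williamson etherification with retention at C2, giving 13.

Step 12. Phenoxide oxygens may be alkylated by the C9 alkoxyphosphonium ion in competition with the carboxylate, and the polar triphenol may be hard to separate from phosphine oxide and hydrazide. The fallback masks all phenols and activates the acid and not the alcohol; it sets out from 14 (and 16) and comes back at 17.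
- Ac2O/pyridine gives (2S,3S,4R)-2-(4-acetoxy-3-methoxyphenyl)-4-(4-acetoxy-3-methoxybenzyl)-3-[(tert-butyldiphenylsilyloxy)methyl]oxolane F9.
- HF·pyridine (THF) removes the silyl ether to give [(2S,3S,4R)-2-(4-acetoxy-3-methoxyphenyl)-4-(4-acetoxy-3-methoxybenzyl)oxolan-3-yl]methanol F10.
- 16 is acetylated (Ac2O, pyridine) to (E)-3-(4-acetoxyphenyl)prop-2-enoic acid F11.
- Steglich coupling of F10 with F11 (N-(3-dimethylaminopropyl)-N'-ethylcarbodiimide hydrochloride, DMAP, CH2Cl2) gives [(2S,3S,4R)-2-(4-acetoxy-3-methoxyphenyl)-4-(4-acetoxy-3-methoxybenzyl)oxolan-3-yl]methyl (E)-3-(4-acetoxyphenyl)prop-2-enoate F12.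
- NH4OAc in aqueous MeOH at rt cleaves the three aryl acetates selectively, leaving the alkyl enoate, and gives 17.

## Further compounds

F1 | step 6 | (2R,3S)-3-hydroxy-3-[3-methoxy-4-(tosyloxy)phenyl]-2-(prop-2-enyl)propanal | C=CC[C@@H](C=O)[C@@H](c1ccc(OS(=O)(=O)c2ccc(C)cc2)c(OC)c1)O
F2 | step 6 | (1S,2S)-1-[3-methoxy-4-(tosyloxy)phenyl]-2-(prop-2-enyl)propane-1,3-diol | C=CC[C@@H](CO)[C@@H](c1ccc(OS(=O)(=O)c2ccc(C)cc2)c(OC)c1)O
F3 | step 6 | (1S,2S)-2-[(tert-butyldiphenylsilyloxy)methyl]-1-[3-methoxy-4-(tosyloxy)phenyl]pent-4-en-1-ol | C=CC[C@@H](CO[Si](c1ccccc1)(c1ccccc1)C(C)(C)C)[C@@H](c1ccc(OS(=O)(=O)c2ccc(C)cc2)c(OC)c1)O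
F4 | step 6 | (4S,5S)-4-[(tert-butyldiphenylsilyloxy)methyl]-5-[3-methoxy-4-(tosyloxy)phenyl]tetrahydrofuran-2-ol (both anomers) | OC1C[C@@H](CO[Si](c2ccccc2)(c2ccccc2)C(C)(C)C)[C@@H](c2ccc(OS(=O)(=O)c3ccc(C)cc3)c(OC)c2)O1
F5 | step 7 | (3S,4S,5S)-3-{hydroxy[3-methoxy-4-(tosyloxy)phenyl]methyl}-4-[(tert-butyldiphenylsilyloxy)methyl]-5-[3-methoxy-4-(tosyloxy)phenyl]dihydrofuran-2(3H)-one (carbinol epimers) | O=C1[C@H](C(O)c2ccc(OS(=O)(=O)c3ccc(C)cc3)c(OC)c2)[C@@H](CO[Si](c2ccccc2)(c2ccccc2)C(C)(C)C)[C@@H](c2ccc(OS(=O)(=O)c3ccc(C)cc3)c(OC)c2)O1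
F6 | step 7 | O-phenyl thionocarbonate of F5 | O=C1[C@H](C(OC(=S)Oc2ccccc2)c2ccc(OS(=O)(=O)c3ccc(C)cc3)c(OC)c2)[C@@H](CO[Si](c2ccccc2)(c2ccccc2)C(C)(C)C)[C@@H](c2ccc(OS(=O)(=O)c3ccc(C)cc3)c(OC)c2)O1
F7 | step 9 | (1S,2S,3R)-3-[3-methoxy-4-(tosyloxy)benzyl]-2-[(tert-butyldiphenylsilyloxy)methyl]-1-[3-methoxy-4-(tosyloxy)phenyl]butane-1,4-diol | COc1cc(C[C@@H](CO)[C@@H](CO[Si](c5ccccc5)(c6ccccc6)C(C)(C)C)[C@H](O)c3ccc(OS(=O)(=O)c4ccc(C)cc4)c(OC)c3)ccc1OS(=O)(=O)c1ccc(C)cc1
F8 | step 9 | (2R,3S,4S)-4-hydroxy-2-[3-methoxy-4-(tosyloxy)benzyl]-3-[(tert-butyldiphenylsilyloxy)methyl]-4-[3-methoxy-4-(tosyloxy)phenyl]butyl methanesulfonate | COc1cc(C[C@@H](COS(C)(=O)=O)[C@@H](CO[Si](c5ccccc5)(c6ccccc6)C(C)(C)C)[C@H](O)c3ccc(OS(=O)(=O)c4ccc(C)cc4)c(OC)c3)ccc1OS(=O)(=O)c1ccc(C)cc1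
F9 | step 12 | (2S,3S,4R)-2-(4-acetoxy-3-methoxyphenyl)-4-(4-acetoxy-3-methoxybenzyl)-3-[(tert-butyldiphenylsilyloxy)methyl]oxolane | COc1cc(C[C@H]2CO[C@H](c3ccc(OC(C)=O)c(OC)c3)[C@@H]2CO[Si](c5ccccc5)(c6ccccc6)C(C)(C)C)ccc1OC(C)=O
F10 | step 12 | [(2S,3S,4R)-2-(4-acetoxy-3-methoxyphenyl)-4-(4-acetoxy-3-methoxybenzyl)oxolan-3-yl]methanol | COc1cc(C[C@H]2CO[C@H](c3ccc(OC(C)=O)c(OC)c3)[C@@H]2CO)ccc1OC(C)=O
F11 | step 12 | (E)-3-(4-acetoxyphenyl)prop-2-enoic acid | CC(=O)Oc1ccc(/C=C/C(=O)O)cc1
F12 | step 12 | [(2S,3S,4R)-2-(4-acetoxy-3-methoxyphenyl)-4-(4-acetoxy-3-methoxybenzyl)oxolan-3-yl]methyl (E)-3-(4-acetoxyphenyl)prop-2-enoate | COc1cc(C[C@H]2CO[C@H](c3ccc(OC(C)=O)c(OC)c3)[C@@H]2COC(=O)/C=C/c2ccc(OC(C)=O)cc2)ccc1OC(C)=O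
A1 | alternative 1 | (3S,4R,5R)-3-(hydroxymethyl)-4-{2-[3-methoxy-4-(triisopropylsilyloxy)phenyl]-1,3-dithian-2-yl}-5-[(1R,2S,5R)-menthyloxy]dihydrofuran-2(3H)-one | O=C1[C@H](CO)[C@@H](C2(c3ccc(O[Si](C(C)C)(C(C)C)C(C)C)c(OC)c3)SCCCS2)[C@H](O[C@@H]3C[C@H](C)CC[C@H]3C(C)C)O1
A2 | alternative 1 | (5R)-5-[(1R,2S,5R)-menthyloxy]furan-2(5H)-one | O=C1C=C[C@H](O[C@@H]2C[C@H](C)CC[C@H]2C(C)C)O1
A3 | alternative 1 | 2-[3-methoxy-4-(triisopropylsilyloxy)phenyl]-1,3-dithiane | COc1cc(C2SCCCS2)ccc1O[Si](C(C)C)(C(C)C)C(C)C
A4 | alternative 2 | (2S,3R,4R)-2-[3-methoxy-4-(triisopropylsilyloxy)phenyl]-4-[3-methoxy-4-(triisopropylsilyloxy)benzyl]oxolane-3-carbaldehyde | COc1cc(C[C@H]2CO[C@H](c3ccc(O[Si](C(C)C)(C(C)C)C(C)C)c(OC)c3)[C@@H]2C=O)ccc1O[Si](C(C)C)(C(C)C)C(C)C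
A5 | alternative 2 | (5R)-2-[3-methoxy-4-(triisopropylsilyloxy)phenyl]-5-[3-methoxy-4-(triisopropylsilyloxy)benzyl]-4,5-dihydro-1,3-dioxepine (acetal carbon unassigned) | COc1cc(C[C@H]2COC(c3ccc(O[Si](C(C)C)(C(C)C)C(C)C)c(OC)c3)OC=C2)ccc1O[Si](C(C)C)(C(C)C)C(C)C
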